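**Plan**
Labels: C-a is the CH bearing isobutenyl and C3 of quinolone A. C-b is the ring-fusion CH on C3 of quinolone B. C-c is the ring-fusion OCH next to CMe2. Pyran A holds O–C-c–C-b–C-a and pyran B holds O–CMe2–C-c–C-b.
Cuts, in order: the O–C4(quinolone A) bond of pyran A, then the C-c–H bond (carbinol back to ketone), then C-a–isobutenyl and C-a–C-b together.
Enabling feature: with C-c as a carbonyl inside pyran B, blocked on one side by CMe2, C-b is the only acidic CH2. Condensing it with the 3-formyl carbon of quinolone A makes C-a the β-carbon of an exocyclic enone.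
Forward order: pyran B is built first (quinolone plus prenal, epoxide, hydride shift). The three fragments are then joined at C-a, and pyran A closes last.
Stereochemistry: C-a (R) comes from a chiral diene–rhodium catalyst. C-b (S) and C-c (S) come from a dynamic kinetic transfer hydrogenation that gives the cis carbinol. The ring closure breaks no bond at a stereocentre.

Key step: step 6

Assumption: the arylidene ketone of the key step is taken as the (Z)-isomer (quinolone A syn to the C-c carbonyl, away from the peri lactam C=O of quinolone B), and the sense of induction of the diene and of the ruthenium catalyst is assigned from the accepted models for simpler enones and ketones; if either is reversed, the mirror-image ligand is used and nothing else changes.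

Step 1
Reactants: 1 4-hydroxy-1-methylquinolin-2(1H)-one; 2 3-methylbut-2-enal
Product: 4 N-methylflindersine (2,2,6-trimethyl-2H-pyrano[3,2-c]quinolin-5(6H)-one), via oxatriene 3 (not isolated)
Conditions: ethylenediammonium diacetate (10 mol %), DMF, 100 °C
Reagents that add atoms: none
Why: Knoevenagel condensation at the nucleophilic C3 of 1 gives the (E)-1-oxatriene 3, which closes through the C4 oxygen by oxa-6π electrocyclisation (formal [3+3] annulation, the standard entry to 2,2-dimethylpyranoquinolones) and builds pyran B without a stereocentre.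

Step 2
Reactants: 4 N-methylflindersine
Product: 5 (±)-3,4-epoxy-2,2,6-trimethyl-3,4-dihydro-2H-pyrano[3,2-c]quinolin-5(6H)-one (cis-fused oxirane; racemic)
Conditions: dimethyldioxirane (1.2 equiv), acetone/CH2Cl2, 0 °C
Reagents that add atoms: dimethyldioxirane, CC1(C)OO1
Why: Neutral dioxirane epoxidation of the electron-rich chromene-type C3=C4 alkene avoids the acid-induced opening that peracids cause with such oxiranes, and the racemate is acceptable because both stereocentres are erased in step 3.

Step 3
Reactants: 5 (±)-3,4-epoxide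
Product: 6 2,2,6-trimethyl-2H-pyrano[3,2-c]quinoline-3,5(4H,6H)-dione
Conditions: BF3·OEt2 (20 mol %), CH2Cl2, −40 → 0 °C, high dilution
Reagents that add atoms: none
Why: Meinwald rearrangement, in which the Lewis acid breaks the C4–O bond to a cation stabilised by the ring oxygen through C10b=C4a and a 1,2-hydride shift from C3 delivers the 3-ketone, as known for 2,2-dimethylchromene oxides.

Step 4
Reactants: 1 4-hydroxy-1-methylquinolin-2(1H)-one
Product: 8 4-chloro-1-methyl-2-oxo-1,2-dihydroquinoline-3-carbaldehyde, via iminium chloride 7 (not isolated)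
Conditions: POCl3 (3 equiv), DMF, 0 → 70 °C; then ice-water
Reagents that add atoms: N,N-dimethylformamide, CN(C)C=O; phosphoryl chloride, O=P(Cl)(Cl)Cl; water, O
Why: Vilsmeier–Haack chloroformylation, well known for 4-hydroxy-2-quinolones and 4-hydroxycoumarins, attacks the enolic C3, exchanges the activated 4-oxygen for chloride, and the iminium salt 7 is hydrolysed on quenching.

Step 5
Reactants: 8 4-chloro-1-methyl-2-oxo-1,2-dihydroquinoline-3-carbaldehyde
Product: 9 4-methoxy-1-methyl-2-oxo-1,2-dihydroquinoline-3-carbaldehyde
Conditions: NaOMe (1.05 equiv), MeOH, 0 °C → rt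
Reagents that add atoms: sodium methoxide, [Na+].[O-]C
Why: Addition–elimination (SNAr) at C4 is fast because that carbon is activated by both the 3-formyl group and the lactam carbonyl, while hemiacetal formation at the aldehyde is reversible.

Step 6
Reactants: 6 2,2,6-trimethyl-2H-pyrano[3,2-c]quinoline-3,5(4H,6H)-dione (1.05 equiv); 9 4-methoxy-1-methyl-2-oxo-1,2-dihydroquinoline-3-carbaldehyde; 10 (2-methylprop-1-en-1-yl)boronic acid
Product: 12 (4S)-4-[(1R)-1-(4-methoxy-1-methyl-2-oxoquinolin-3-yl)-3-methylbut-2-enyl]-2,2,6-trimethyl-2H-pyrano[3,2-c]quinoline-3,5(4H,6H)-dione (C-b labile; drawn as the epimer consumed in step 7), via arylidene ketone 11 (not isolated)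
Conditions: (a) K3PO4 (0.5 equiv), 4 Å MS, 1,4-dioxane, 50 °C; (b) same flask: [RhCl(C2H4)2]2 (2.5 mol %), (S,S)-Ph-bod* [(1S,4S)-2,5-diphenylbicyclo[2.2.2]octa-2,5-diene, 5.5 mol %], 10 (2.5 equiv, in portions), H2O (10 equiv), 50 °C
Reagents that add atoms: none
Why: Proposed new method: K3PO4 enolises 6 at C-b, its only acidic position because C-c is flanked on the other side by the quaternary CMe2, and Claisen–Schmidt addition to the non-enolisable aldehyde 9 followed by E1cB loss of water gives the s-cis-locked enone 11, an inorganic base being used because a nucleophilic amine would displace the doubly activated 4-OMe of 9. In the same flask the hydroxo complex of monovalent rhodium formed from [RhCl(C2H4)2]2, the diene and aqueous base transmetalates with 10, the C-a=C-b bond inserts into the Rh–alkenyl bond with carbon delivery to C-a, and water protonates the oxa-π-allyl enolate at C-b and returns Rh–OH. The closest known reaction type is the Hayashi–Miyaura asymmetric 1,4-addition of alkenylboronic acids to enones and to doubly activated arylidene acceptors; unproven are its extension to a singly activated, trisubstituted α,β-diaryl exocyclic enone and its telescoping with the condensation, which should succeed because the α-aryl group stabilises the developing enolate, the twisted quinolone A ring cannot donate its 4-OMe density into the enone, and diene ligands give the most reactive alkenylrhodium species. No ring closes in this step. C-a is controlled by the C2-symmetric diene, whose phenyl groups leave only the Re face of C-a of the (Z)-enone open to the Rh–C bond and so give (R), whereas C-b results from unselective protonation and remains labile, exactly as step 7 requires. The step needs 1,4- rather than 1,2-addition, secured by consuming 9 completely before rhodium is added and by the neopentyl-type shielding of the C-c carbonyl, and it needs the C4–OMe group of quinolone A to survive, secured because methoxide, unlike chloride, is too poor a leaving group for the stabilised enolate oxygen to expel at 50 °C.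

Step 7
Reactants: 12 conjugate-addition ketone (C-b epimers in equilibrium)
Product: 13 (3S,4S)-3-hydroxy-4-[(1R)-1-(4-methoxy-1-methyl-2-oxoquinolin-3-yl)-3-methylbut-2-enyl]-2,2,6-trimethyl-3,4-dihydro-2H-pyrano[3,2-c]quinolin-5(6H)-one
Conditions: RuCl[(R,R)-TsDPEN](p-cymene) (3 mol %), HCO2H/Et3N (1:1), EtOAc, 40 °C
Reagents that add atoms: none
Why: Noyori–Ikariya asymmetric transfer hydrogenation with dynamic kinetic resolution, known for α-substituted cyclic ketones and for ring ketones next to quaternary carbons, works here because Et3N epimerises the acidic α-aryl C-b–H faster than reduction, the C-b side chain sits pseudoaxial to escape the peri lactam C=O so that Ru–H can only approach anti to it and give a cis carbinol, and the (R,R)-catalyst, holding the CMe2 side away from its η6-arene, delivers hydride to the Re face of C-c and thereby drains the (S)-C-b epimer into (3S,4S)-13 without touching the isobutenyl alkene.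

Step 8
Reactants: 13 cis-carbinol
Product: 14 target CNP0107253.2 (pyrans A and B cis-fused at C-b–C-c; isobutenyl at C-a on the same face as H-b and H-c; C-a R and C-b S and C-c S)
Conditions: NaH (1.5 equiv), THF, 0 → 60 °C; then H2O
Reagents that add atoms: none
Why: Intramolecular addition–elimination (SNAr-type alkoxy exchange on a β-alkoxy-α,β-unsaturated lactam, 6-endo-trig) lets the C-c alkoxide add to C4 of quinolone A and expel methoxide, which closes pyran A, is driven by release of the small alkoxide, and retains all three configurations because no bond at C-a, C-b or C-c is broken.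

**Compound list**
1 | 4-hydroxy-1-methylquinolin-2(1H)-one | Cn1c(=O)cc(O)c2ccccc21 | starting material
2 | 3-methylbut-2-enal | CC(C)=CC=O | starting material
3 | (E)-1-methyl-3-(3-methylbut-2-enylidene)quinoline-2,4(1H,3H)-dione (dienyl chain syn to C4=O) | CC(C)=C/C=C1\C(=O)c2ccccc2N(C)C1=O | intermediate
4 | N-methylflindersine, 2,2,6-trimethyl-2H-pyrano[3,2-c]quinolin-5(6H)-one | CC1(C)C=Cc2c(O1)c1ccccc1n(C)c2=O | intermediate
5 | (±)-3,4-epoxy-2,2,6-trimethyl-3,4-dihydro-2H-pyrano[3,2-c]quinolin-5(6H)-one (one enantiomer drawn) | CC1(C)Oc2c(c(=O)n(C)c3ccccc23)[C@@H]2O[C@H]12 | intermediate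
6 | 2,2,6-trimethyl-2H-pyrano[3,2-c]quinoline-3,5(4H,6H)-dione | CC1(C)Oc2c(CC1=O)c(=O)n(C)c1ccccc21 | intermediate
7 | (4-chloro-1-methyl-2-oxoquinolin-3-yl)methylidene-dimethyliminium chloride | C[N+](C)=Cc1c(Cl)c2ccccc2n(C)c1=O.[Cl-] | intermediate
8 | 4-chloro-1-methyl-2-oxo-1,2-dihydroquinoline-3-carbaldehyde | Cn1c(=O)c(C=O)c(Cl)c2ccccc21 | intermediate
9 | 4-methoxy-1-methyl-2-oxo-1,2-dihydroquinoline-3-carbaldehyde | COc1c(C=O)c(=O)n(C)c2ccccc12 | intermediate
10 | (2-methylprop-1-en-1-yl)boronic acid | CC(C)=CB(O)O | starting material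
11 | (Z)-4-[(4-methoxy-1-methyl-2-oxoquinolin-3-yl)methylidene]-2,2,6-trimethyl-2H-pyrano[3,2-c]quinoline-3,5(4H,6H)-dione | COc1c(/C=C2\C(=O)C(C)(C)Oc3c2c(=O)n(C)c2ccccc32)c(=O)n(C)c2ccccc12 | intermediate
12 | (4S)-4-[(1R)-1-(4-methoxy-1-methyl-2-oxoquinolin-3-yl)-3-methylbut-2-enyl]-2,2,6-trimethyl-2H-pyrano[3,2-c]quinoline-3,5(4H,6H)-dione | CC(C)=C[C@@H](c1c(OC)c2ccccc2n(C)c1=O)[C@@H]1C(=O)C(C)(C)Oc2c1c(=O)n(C)c1ccccc21 | intermediate
13 | (3S,4S)-3-hydroxy-4-[(1R)-1-(4-methoxy-1-methyl-2-oxoquinolin-3-yl)-3-methylbut-2-enyl]-2,2,6-trimethyl-3,4-dihydro-2H-pyrano[3,2-c]quinolin-5(6H)-one | CC(C)=C[C@@H](c1c(OC)c2ccccc2n(C)c1=O)[C@@H]1[C@H](O)C(C)(C)Oc2c1c(=O)n(C)c1ccccc21 | intermediate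
14 | CNP0107253.2, cis-fused bis(pyranoquinolinone), C-a (R), C-b (S), C-c (S) | CC(C)=C[C@H]1c2c(c3ccccc3n(C)c2=O)O[C@H]2[C@@H]1c1c(c3ccccc3n(C)c1=O)OC2(C)C | target

**Totals**
Total steps: 8. Longest linear sequence: 6 steps (1, 2, 3, 6, 7, 8). Steps 4 and 5 form the convergent branch.

**Steps most likely to fail**

Step 6. Three things may go wrong:
- Insertion of the crowded trisubstituted alkene into the Rh–alkenyl bond may be slower than protodeboronation of the boronic acid.
- Insertion may also be slower than water-induced retro-aldol cleavage of the enone.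
- Face selection on an α,β-diaryl enone may be poor.

The fallback sets out from 9 and 6 and returns at 12. It uses known chemistry and forms C-a–C-b by allylic alkylation instead of conjugate addition.
- Aldehyde 9 is treated with 2-methylprop-1-enylmagnesium bromide (THF, −78 °C) to give the racemic allylic alcohol 3-(1-hydroxy-3-methylbut-2-enyl)-4-methoxy-1-methylquinolin-2(1H)-one F1.
- Methyl chloroformate and pyridine convert this into 1-(4-methoxy-1-methyl-2-oxoquinolin-3-yl)-3-methylbut-2-enyl methyl carbonate F2.
- A Tsuji–Trost asymmetric allylic alkylation of 6 with the carbonate follows (Pd2(dba)3·CHCl3 as source of zerovalent palladium, DACH-phenyl Trost ligand in the enantiomer that gives (R) at C-a, CH2Cl2, rt).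
- The liberated methoxide serves as the base. The π-allyl complex of divalent palladium racemises by π–σ–π exchange at its gem-dimethyl terminus, so both carbonate enantiomers converge.
- The soft α-aryl enolate attacks the less substituted terminus C-a, giving 12.

Step 7. Hydride transfer to a carbonyl flanked by a quaternary and a tertiary carbon may be too slow. Catalyst control may also be overridden by the existing C-a centre, which would erode diastereoselection.

The fallback sets out from 12 and returns at 13. It relies on substrate control with recycling.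
- Luche reduction (NaBH4, CeCl3·7H2O, MeOH/THF, −40 °C) attacks both C-b epimers anti to the pseudoaxial side chain.
- This should give 13 together with the second cis carbinol, (3R,4R)-3-hydroxy-4-[(1R)-1-(4-methoxy-1-methyl-2-oxoquinolin-3-yl)-3-methylbut-2-enyl]-2,2,6-trimethyl-3,4-dihydro-2H-pyrano[3,2-c]quinolin-5(6H)-one F3.
- The two diastereomers are separated by chromatography.
- The unwanted one is re-oxidised with Dess–Martin periodinane to (4R)-4-[(1R)-1-(4-methoxy-1-methyl-2-oxoquinolin-3-yl)-3-methylbut-2-enyl]-2,2,6-trimethyl-2H-pyrano[3,2-c]quinoline-3,5(4H,6H)-dione F4.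
- Et3N re-equilibrates that ketone with 12 for a further pass.

Step 8. Addition of the hindered alkoxide to the electron-rich, C3-alkylated C4 position may be sluggish. That would leave time for migration of the alkoxide onto C4 of quinolone B, with pyran-to-furan ring contraction.

The fallback sets out from 13 and returns at 14. It exchanges the leaving group.
- NaSEt (DMF, 100 °C) removes the O-methyl group by SN2 attack at carbon. The product is (3S,4S)-3-hydroxy-4-[(1R)-1-(4-hydroxy-1-methyl-2-oxoquinolin-3-yl)-3-methylbut-2-enyl]-2,2,6-trimethyl-3,4-dihydro-2H-pyrano[3,2-c]quinolin-5(6H)-one F5.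
- TsCl and Et3N (CH2Cl2, 0 °C) sulfonylate only the acidic 4-OH, giving the quinolone A 4-tosylate of the (3S,4S,1R)-carbinol F6.
- NaH (THF, 0 °C → rt) then closes pyran A by displacing the sulfonate. Configuration at C-c is retained because the carbinol C–O bond is never broken.

**Further compounds**
F1 | step 6 | (±)-3-(1-hydroxy-3-methylbut-2-enyl)-4-methoxy-1-methylquinolin-2(1H)-one | COc1c(C(O)C=C(C)C)c(=O)n(C)c2ccccc12
F2 | step 6 | (±)-1-(4-methoxy-1-methyl-2-oxoquinolin-3-yl)-3-methylbut-2-enyl methyl carbonate | COC(=O)OC(C=C(C)C)c1c(OC)c2ccccc2n(C)c1=O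
F3 | step 7 | (3R,4R)-3-hydroxy-4-[(1R)-1-(4-methoxy-1-methyl-2-oxoquinolin-3-yl)-3-methylbut-2-enyl]-2,2,6-trimethyl-3,4-dihydro-2H-pyrano[3,2-c]quinolin-5(6H)-one | CC(C)=C[C@@H](c1c(OC)c2ccccc2n(C)c1=O)[C@H]1[C@@H](O)C(C)(C)Oc2c1c(=O)n(C)c1ccccc21
F4 | step 7 | (4R)-4-[(1R)-1-(4-methoxy-1-methyl-2-oxoquinolin-3-yl)-3-methylbut-2-enyl]-2,2,6-trimethyl-2H-pyrano[3,2-c]quinoline-3,5(4H,6H)-dione | CC(C)=C[C@@H](c1c(OC)c2ccccc2n(C)c1=O)[C@H]1C(=O)C(C)(C)Oc2c1c(=O)n(C)c1ccccc21
F5 | step 8 | (3S,4S)-3-hydroxy-4-[(1R)-1-(4-hydroxy-1-methyl-2-oxoquinolin-3-yl)-3-methylbut-2-enyl]-2,2,6-trimethyl-3,4-dihydro-2H-pyrano[3,2-c]quinolin-5(6H)-one | CC(C)=C[C@@H](c1c(O)c2ccccc2n(C)c1=O)[C@@H]1[C@H](O)C(C)(C)Oc2c1c(=O)n(C)c1ccccc21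
F6 | step 8 | 3-{(1R)-1-[(3S,4S)-3-hydroxy-2,2,6-trimethyl-5-oxo-3,4,5,6-tetrahydro-2H-pyrano[3,2-c]quinolin-4-yl]-3-methylbut-2-enyl}-1-methyl-2-oxoquinolin-4-yl 4-methylbenzenesulfonate | CC(C)=C[C@@H](c1c(OS(=O)(=O)c2ccc(C)cc2)c2ccccc2n(C)c1=O)[C@@H]1[C@H](O)C(C)(C)Oc2c1c(=O)n(C)c1ccccc21
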